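## Retrosynthetic overview

1. Target ⇐ isopropenyl congener (selective hydrogenation) ⇐ C6–O bond made with inversion (Mitsunobu acetate) from the 6,7-trans ring alcohol.
2. The ten-membered ring (the only ring) ⇐ C6–C7 closure of an open-chain chloro enal by intramolecular allylchromium addition.
3. Key C3–O bond ⇐ enantioselective γ-angeloyloxylation of (2E,6Z)-farnesal with diangeloyl peroxide (two angelic acids joined through H2O2) via a dienamine; ester and (S) centre arrive in one step.
4. (2E,6Z)-Farnesal ⇐ nerylacetone (Horner–Wadsworth–Emmons olefination with a Weinreb phosphonate, then reduction).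

Assumption: nerylacetone, angelic acid and phosphonate 2 are purchased (nerylacetone is otherwise two steps from nerol). Aminocatalyst A is taken as available; otherwise it is made by standard squaramide chemistry from dimethyl squarate, 3,5-bis(trifluoromethyl)aniline and tert-butyl 2-(aminomethyl)pyrrolidine-1-carboxylate, and this is not counted. The C10 epimers of 9 are carried as a mixture.

Conventions: open-chain compounds use farnesane numbering (C1 = carbonyl carbon). Ring compounds use germacrane numbering (C3 bears the angelate, C6 the second oxygen, C7 the three-carbon side chain, C1=C10 is the Z alkene, C4=C5 the E alkene). With isopropenyl on C7 the target-like arrangement at C6 is called S; with isopropyl it is called R (priority change only).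

Catalyst A (step 4; one enantiomer, whose hand the structures of A and 7 do not show): 3-{[3,5-bis(trifluoromethyl)phenyl]amino}-4-[(pyrrolidin-2-ylmethyl)amino]cyclobut-3-ene-1,2-dione, O=C1C(=O)C(NCC2CCCN2)=C1Nc1cc(C(F)(F)F)cc(C(F)(F)F)c1

## Route

Step 1
Reactants: 1 nerylacetone [(5Z)-6,10-dimethylundeca-5,9-dien-2-one]; 2 diethyl [2-(methoxy(methyl)amino)-2-oxoethyl]phosphonate
Product: 3 (2E,6Z)-N-methoxy-N,3,7,11-tetramethyldodeca-2,6,10-trienamide
Conditions: NaH, THF, 0 to 50 °C; 2E isomer separated on silica
Reagents that add atoms: none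
Why: Horner–Wadsworth–Emmons olefination of the methyl ketone with the stabilised phosphonate anion is E-selective (about 4:1), leaves the (Z)-alkene of nerylacetone untouched and creates no stereocentre.

Step 2
Reactants: 3 (2E,6Z)-N-methoxy-N,3,7,11-tetramethyldodeca-2,6,10-trienamide
Product: 4 (2E,6Z)-3,7,11-trimethyldodeca-2,6,10-trienal [(2E,6Z)-farnesal]
Conditions: i-Bu2AlH (1.2 equiv), THF, −78 °C; aq. potassium sodium tartrate
Reagents that add atoms: none
Why: Weinreb amide reduction stops at the aldehyde because chelation by the N-methoxy group prevents over-reduction, and the hydride adds 1,2 so both alkene geometries are kept.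

Step 3
Reactants: 5 angelic acid [(2Z)-2-methylbut-2-enoic acid] (2 equiv per molecule of 6)
Product: 6 diangeloyl peroxide [bis((2Z)-2-methylbut-2-enoyl) peroxide]
Conditions: 5 (2.0 equiv), H2O2 (50% aq., 1.0 equiv), DCC (2.0 equiv), CH2Cl2, −10 to 0 °C; kept as a titrated solution
Reagents that add atoms: angelic acid (the second equivalent of 5), C/C=C(/C)C(=O)O; hydrogen peroxide, OO
Why: Carbodiimide-mediated diacyl peroxide synthesis, in which two molecules of 5 are joined through the two oxygens of hydrogen peroxide while each DCC takes up one water (2 RCO2H + H2O2 + 2 DCC → (RCO2)2 + 2 dicyclohexylurea), runs cold and without nucleophilic catalysts, so the (Z)-geometry of the angeloyl group is not isomerised to tiglate and no stereocentre is involved.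

Step 4
Reactants: 4 (2E,6Z)-farnesal; 6 diangeloyl peroxide
Product: 8 (2E,4S,6Z)-3,7,11-trimethyl-1-oxododeca-2,6,10-trien-4-yl (2Z)-2-methylbut-2-enoate, via dienamine 7 (not isolated)
Conditions: catalyst A (20 mol %) in the enantiomer that leads to the 4S series, 6 (1.2 equiv), hydroquinone (10 mol %), CH2Cl2, −20 °C; released angelic acid recovered by NaHCO3 extraction
Reagents that add atoms: none
Why: Proposed new method: an amine-catalysed, hydrogen-bond-directed enantioselective γ-acyloxylation of a β-methyl enal, in which the pyrrolidine nitrogen of A condenses with 4 to give the thermodynamic (1E,3E)-dienamine 7 (deprotonation at the C4 methylene, not the C3 methyl), the squaramide N–H bonds bind a carbonyl oxygen of 6 and hold its O–O bond over C4, and C4 attacks the peroxide oxygen in an SN2-type displacement of angelate on its Si face (the face carrying the squaramide arm), after which hydrolysis releases the conjugated (2E)-enal with the (4S) centre and the ester already in place; α-attack is disfavoured because it would give a deconjugated product at a carbon flanked by the C3 methyl and the catalyst, and the rapidly equilibrating dienamine isomers funnel through the one that fits the bound peroxide; the closest known reaction types are the amine-catalysed α-benzoyloxylation of aldehydes with dibenzoyl peroxide and the dienamine-mediated γ-amination of enals with azodicarboxylates.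

Step 5
Reactants: 8 (2E,4S,6Z)-3,7,11-trimethyl-1-oxododeca-2,6,10-trien-4-yl (2Z)-2-methylbut-2-enoate
Product: 9 (2E,4S,6Z)-10-chloro-3,7,11-trimethyl-1-oxododeca-2,6,11-trien-4-yl (2Z)-2-methylbut-2-enoate (C10 epimers)
Conditions: NCS (1.05 equiv), PhSeCl (10 mol %), CH2Cl2, 25 °C
Reagents that add atoms: N-chlorosuccinimide, O=C1CCC(=O)N1Cl
Why: Selenium-catalysed ene-type allylic chlorination turns the terminal isopropylidene into the rearranged secondary allylic chloride; the enal and angelate alkenes are electron-poor and inert, the 6,7-(Z)-alkene is more hindered and inductively deactivated by the homoallylic C4 ester, and the unselectively formed C10 centre is erased in step 6.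

Step 6
Reactants: 9 (2E,4S,6Z)-10-chloro-3,7,11-trimethyl-1-oxododeca-2,6,11-trien-4-yl (2Z)-2-methylbut-2-enoate
Product: 11 (3S,6R,7S)-6-hydroxygermacra-1(10)Z,4E,11-trien-3-yl angelate [(1S,2E,4R,5S,8Z)-4-hydroxy-2,8-dimethyl-5-(prop-1-en-2-yl)cyclodeca-2,8-dien-1-yl (2Z)-2-methylbut-2-enoate], via allylchromium 10 (not isolated)
Conditions: CrCl2 (8 equiv), THF–DMF 4:1, 25 °C, 9 added by syringe pump to 3 mM
Reagents that add atoms: none
Why: Intramolecular Nozaki–Hiyama–Kishi-type allylation, in which divalent chromium inserts into the allylic C–Cl bond to give allylchromium 10 (trivalent chromium) that adds through its γ-carbon to the aldehyde in a six-membered chair transition state; γ-substituted allylchromium reagents are anti-selective whatever the halide configuration, which gives the 6,7-trans ring alcohol, and of the two trans isomers the (6R,7S) one is expected to dominate because its ring-forming conformer keeps the C3 ester pseudo-equatorial on the ring periphery (minor diastereomer removed by chromatography).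

Step 7
Reactants: 11 (3S,6R,7S)-6-hydroxygermacra-1(10)Z,4E,11-trien-3-yl angelate
Product: 13 (3S,6S,7S)-6-acetoxygermacra-1(10)Z,4E,11-trien-3-yl angelate [(1S,2E,4S,5S,8Z)-4-acetoxy-2,8-dimethyl-5-(prop-1-en-2-yl)cyclodeca-2,8-dien-1-yl (2Z)-2-methylbut-2-enoate], via alkoxyphosphonium 12 (not isolated)
Conditions: PPh3, DIAD, AcOH (2 equiv each), toluene, 0 to 25 °C
Reagents that add atoms: acetic acid, CC(=O)O
Why: Mitsunobu reaction, in which the C6 hydroxyl is activated as alkoxyphosphonium 12 and displaced by acetate in an SN2 step with inversion, turning the 6,7-trans alcohol into the required 6,7-cis acetate without touching C3 or C7.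

Step 8
Reactants: 13 (3S,6S,7S)-6-acetoxygermacra-1(10)Z,4E,11-trien-3-yl angelate
Product: 14 target, (3S,6R,7S)-6-acetoxygermacra-1(10)Z,4E-dien-3-yl angelate [(1S,2E,4R,5S,8Z)-4-acetoxy-2,8-dimethyl-5-(propan-2-yl)cyclodeca-2,8-dien-1-yl (2Z)-2-methylbut-2-enoate]
Conditions: H2 (1 atm), RhCl(PPh3)3 (10 mol %), benzene, 25 °C
Reagents that add atoms: none
Why: Homogeneous hydrogenation with RhCl(PPh3)3 reduces the unhindered 1,1-disubstituted isopropenyl alkene far faster than the two trisubstituted ring alkenes and the conjugated angelate alkene, does not hydrogenolyse allylic esters, and creates or disturbs no stereocentre.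

## Compound list

1 | nerylacetone, (5Z)-6,10-dimethylundeca-5,9-dien-2-one | CC(=O)CC/C=C(/C)CCC=C(C)C | starting material
2 | diethyl [2-(methoxy(methyl)amino)-2-oxoethyl]phosphonate | CCOP(=O)(OCC)CC(=O)N(C)OC | starting material
3 | (2E,6Z)-N-methoxy-N,3,7,11-tetramethyldodeca-2,6,10-trienamide | CON(C)C(=O)/C=C(\C)CC/C=C(/C)CCC=C(C)C | intermediate
4 | (2E,6Z)-3,7,11-trimethyldodeca-2,6,10-trienal | O=C/C=C(\C)CC/C=C(/C)CCC=C(C)C | intermediate
5 | angelic acid, (2Z)-2-methylbut-2-enoic acid | C/C=C(/C)C(=O)O | starting material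
6 | diangeloyl peroxide | C/C=C(/C)C(=O)OOC(=O)/C(C)=C\C | intermediate
7 | (1E,3E,6Z)-dienamine of 4 on the pyrrolidine nitrogen of catalyst A | CC(C)=CCC/C(C)=C\C/C=C(C)/C=C/N1CCCC1CNC1=C(Nc2cc(C(F)(F)F)cc(C(F)(F)F)c2)C(=O)C1=O | intermediate
8 | (2E,4S,6Z)-3,7,11-trimethyl-1-oxododeca-2,6,10-trien-4-yl (2Z)-2-methylbut-2-enoate | O=C/C=C(\C)[C@@H](OC(=O)/C(C)=C\C)C/C=C(/C)CCC=C(C)C | intermediate
9 | (2E,4S,6Z)-10-chloro-3,7,11-trimethyl-1-oxododeca-2,6,11-trien-4-yl (2Z)-2-methylbut-2-enoate, C10 epimers | O=C/C=C(\C)[C@@H](OC(=O)/C(C)=C\C)C/C=C(/C)CCC(Cl)C(C)=C | intermediate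
10 | allylchromium dichloride from 9, chromium on C12 | O=C/C=C(\C)[C@@H](OC(=O)/C(C)=C\C)C/C=C(/C)CCC=C(C)C[Cr](Cl)Cl | intermediate
11 | (1S,2E,4R,5S,8Z)-4-hydroxy-2,8-dimethyl-5-(prop-1-en-2-yl)cyclodeca-2,8-dien-1-yl (2Z)-2-methylbut-2-enoate | C/C=C(/C)C(=O)O[C@H]1C/C=C(/C)CC[C@@H](C(C)=C)[C@H](O)/C=C/1C | intermediate
12 | C6 alkoxytriphenylphosphonium acetate of 11 | C/C=C(/C)C(=O)O[C@H]1C/C=C(/C)CC[C@@H](C(C)=C)[C@H](O[P+](c2ccccc2)(c2ccccc2)c2ccccc2)/C=C/1C.CC(=O)[O-] | intermediate
13 | (1S,2E,4S,5S,8Z)-4-acetoxy-2,8-dimethyl-5-(prop-1-en-2-yl)cyclodeca-2,8-dien-1-yl (2Z)-2-methylbut-2-enoate | C/C=C(/C)C(=O)O[C@H]1C/C=C(/C)CC[C@@H](C(C)=C)[C@@H](OC(C)=O)/C=C/1C | intermediate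
14 | (1S,2E,4R,5S,8Z)-4-acetoxy-2,8-dimethyl-5-(propan-2-yl)cyclodeca-2,8-dien-1-yl (2Z)-2-methylbut-2-enoate | C/C=C(/C)C(=O)O[C@H]1C/C=C(/C)CC[C@@H](C(C)C)[C@@H](OC(C)=O)/C=C/1C | target

## Step count and risks

Total steps: 8. Longest linear sequence: 7 (1 → 3 → 4 → 8 → 9 → 11 → 13 → 14); step 3 is a one-step side branch.

Step 4 (proposed new method). It may give α- instead of γ-oxygenation, oxygenation at the C3 methyl, low enantioselectivity, or N-acyloxylation of the catalyst. Whichever antipode of A delivers the drawn enantiomer of 8 is used. The fallback uses known chemistry, sets out from 1 and returns at 8. D-Proline-catalysed α-aminoxylation of 1 with nitrosobenzene at the C3 methylene gives (3S,5Z)-6,10-dimethyl-3-[(phenylamino)oxy]undeca-5,9-dien-2-one F1. N–O cleavage with Zn/AcOH gives hydroxy ketone F2. Wittig olefination with Ph3P=CHCO2Et (toluene, 80 °C) gives the (2E)-γ-hydroxy enoate F3. Reduction with i-Bu2AlH gives diol F4. TEMPO/PhI(OAc)2 oxidises only the primary allylic alcohol to give hydroxy enal F5. Esterification of F5 with the mixed anhydride preformed from 5 and 2,4,6-trichlorobenzoyl chloride (NaHCO3, toluene, 80 °C, no nucleophilic amine catalyst) gives 8.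

Step 5. The 6,7-(Z)-alkene may compete with the terminal alkene and give regioisomeric chlorides that are hard to separate. The fallback sets out from 8 and returns at 11. Terminal allylic oxidation with SeO2 (cat.)/t-BuOOH at the (E)-methyl gives the 12-hydroxy compound F6. One-pot treatment with MsCl, Et3N and LiCl gives the primary allylic chloride F7. Under the conditions of step 6, F7 gives the same allylchromium 10 and closes to 11.

Step 6. The macrocyclisation may give oligomers or the wrong trans diastereomer, since control by the remote C3 centre is not assured. The fallback sets out from 9 and returns at 13. Stannylation with Bu3SnSnBu3 under zerovalent palladium catalysis (Pd(PPh3)4) gives the isolable allylstannane F8. BF3·OEt2 at −78 °C under high dilution closes the ring through an open transition state, which is syn-selective and gives the 6,7-cis alcohol F9 directly. Plain acetylation (Ac2O, pyridine) then gives 13, so the inversion of step 7 is not needed.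

## Further compounds

F1 | step 4 | (3S,5Z)-6,10-dimethyl-3-[(phenylamino)oxy]undeca-5,9-dien-2-one | CC(=O)[C@@H](ONc1ccccc1)C/C=C(/C)CCC=C(C)C
F2 | step 4 | (3S,5Z)-3-hydroxy-6,10-dimethylundeca-5,9-dien-2-one | CC(=O)[C@@H](O)C/C=C(/C)CCC=C(C)C
F3 | step 4 | ethyl (2E,4S,6Z)-4-hydroxy-3,7,11-trimethyldodeca-2,6,10-trienoate | CCOC(=O)/C=C(\C)[C@@H](O)C/C=C(/C)CCC=C(C)C
F4 | step 4 | (2E,4S,6Z)-3,7,11-trimethyldodeca-2,6,10-triene-1,4-diol | OC/C=C(\C)[C@@H](O)C/C=C(/C)CCC=C(C)C
F5 | step 4 | (2E,4S,6Z)-4-hydroxy-3,7,11-trimethyldodeca-2,6,10-trienal | O=C/C=C(\C)[C@@H](O)C/C=C(/C)CCC=C(C)C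
F6 | step 5 | (2E,4S,6Z,10E)-12-hydroxy-3,7,11-trimethyl-1-oxododeca-2,6,10-trien-4-yl (2Z)-2-methylbut-2-enoate | O=C/C=C(\C)[C@@H](OC(=O)/C(C)=C\C)C/C=C(/C)CC/C=C(\C)CO
F7 | step 5 | (2E,4S,6Z,10E)-12-chloro-3,7,11-trimethyl-1-oxododeca-2,6,10-trien-4-yl (2Z)-2-methylbut-2-enoate | O=C/C=C(\C)[C@@H](OC(=O)/C(C)=C\C)C/C=C(/C)CC/C=C(\C)CCl
F8 | step 6 | (2E,4S,6Z)-3,7,11-trimethyl-1-oxo-12-(tributylstannyl)dodeca-2,6,10-trien-4-yl (2Z)-2-methylbut-2-enoate | O=C/C=C(\C)[C@@H](OC(=O)/C(C)=C\C)C/C=C(/C)CCC=C(C)C[Sn](CCCC)(CCCC)CCCC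
F9 | step 6 | (1S,2E,4S,5S,8Z)-4-hydroxy-2,8-dimethyl-5-(prop-1-en-2-yl)cyclodeca-2,8-dien-1-yl (2Z)-2-methylbut-2-enoate | C/C=C(/C)C(=O)O[C@H]1C/C=C(/C)CC[C@@H](C(C)=C)[C@@H](O)/C=C/1C
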